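**Two steps.** In a one-step world the whole charge ends in one product, whatever its size. Here I saw two steps, and the north-west run and alder differ in charge, alder holding half as much.

| setting | north-west | alder | maple |
|---|---|---|---|
| starting material | 2.4 M | 1.2 M | 1.2 M |
| remark | run made earlier |  |  |
| time |  | 30 h | 75 h |

north-west run (percent of the starting material charged)

| time / h | target / % | intermediate A / % | intermediate B / % | intermediate C / % | side product / % | starting material / % |
|---|---|---|---|---|---|---|
| 0.333 | 0 | 10 | 1 | 1 | 5 | 83 |
| 1.00 | 0 | 15 | 2 | 0 | 25 | 60 |
| 1.50 | 0 | 18 | 0 | 0 | 38 | 44 |
| 2.50 | 2 | 16 | 5 | 3 | 54 | 22 |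
| 4.00 | 0 | 20 | 6 | 0 | 68 | 11 |
| 5.00 | 0 | 14 | 5 | 0 | 71 | 6 |
| 6.00 | 1 | 12 | 6 | 3 | 75 | 5 |

(each reading ± 1.5 percentage points)

- in percentages every species weighs as the starting material in it: one side product counts as two
- what was read earlier has a scatter of 1.5 percentage points, one standard deviation

1. which of these there is most of at the end, counted by the starting material in it, alder (side product / target / intermediate C / intermediate B / intermediate A)
2. which of these there is most of at the end, counted by the starting material in it, maple (side product / target / intermediate C / intermediate B / intermediate A)
3. the largest of these amounts at the end, in percent of the starting material charged, alder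
4. the largest of these amounts at the end, in percent of the starting material charged, maple

**The reading.** In the north-west run intermediate A held between 15 % and 20 % while starting material fell from 60 % to 11 %. So I assumed starting material → intermediate A, then starting material + intermediate A → side product. Both rates carry c(starting material), so their ratio depends on c(intermediate A). I ignored what leaves intermediate A onward.

**Fraction left.** Let L be the share of the charge outside side product, and N a selectivity factor. Dividing the rates removes time. With starting material gone, L = (1 − exp(−N(1 + L)/2))/N. With a share s remaining, s is subtracted inside the bracket. The last north-west reading put 22.0 % in the pool, with 5 % of starting material left. That gave 1.73 L mol⁻¹, a reading with its scatter. I call this κ, the coupling constant, the coupling rate constant over the formation rate constant; N is κ times the charge.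

**Why they part.** The pool's ceiling, 1/κ, is a concentration of 0.578 M. It is a larger share of alder's charge, 48.1 %, than of the north-west charge, 24.0 %. For alder N is 2.08, so L is 36.6 %, and side product is 63.4 %. Alder's 30 h is longer than 6.00 h, so I took starting material as gone in alder and maple, with the same answer for both.

**The forecast.** It said side product and side product, at 58 % and 58 %, lower than mine, and its ground for one value at both times was “That channel is finished by about 10 h”.

**The flasks.** Alder and maple each gave side product as the largest, at 62.7 % and 62.7 %, against my 63.4 %. Target stood at 6.59 % in alder and 21.6 % in maple, while the longer time left side product where it was.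

    starting material + intermediate A → side product (k = 1.93 × 10⁻⁴ L mol⁻¹ s⁻¹)
    intermediate B → intermediate C (k = 4.47 × 10⁻⁶ s⁻¹)
    starting material → intermediate A (k = 9.69 × 10⁻⁵ s⁻¹)
    intermediate C → target (k = 4.67 × 10⁻⁵ s⁻¹)
    intermediate A → intermediate B (k = 2.30 × 10⁻⁵ s⁻¹)

With 0.30 M charged, κ gives N = 0.520 and side product 31.7 %. That flask gave 30.9 %, with 39.8 % of target, its largest amount.

The runs come from a simulation for an exercise, and the scatter is random.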